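A small charge of D, 1 mol% on Q, starts chains in a flask fed with 20 mM of Q, and the question is how long those chains get.

| setting | south-west | west | north-west | flask |
|---|---|---|---|---|
| Q | 20 mM (fed, over 15 min) | 20 mM (fed, over 15 min) | 10 mM (fed, over 15 min) | 20 mM (fed, over 15 min) |
| D | 0.5 mol% | 2 mol% | 1 mol% | 1 mol% |
| remark | run made earlier; the fed solution adds 0.10 times the starting volume | run made earlier; the fed solution adds 0.10 times the starting volume | run made earlier; the fed solution adds 0.10 times the starting volume | the fed solution adds 0.10 times the starting volume |
| time |  |  |  | 10 h |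

| run | time / h | J / % | Q / % |
|---|---|---|---|
| south-west | 0.833 | 34.2 | 54.5 |
| south-west | 2.50 | 62.7 | 16.3 |
| south-west | 4.00 | 67.0 | 8.0 |
| south-west | 6.00 | 66.9 | 5.7 |
| south-west | 10.0 | 61.9 | 5.5 |
| south-west | 12.0 | 59.7 | 5.2 |
| west | 0.833 | 75.6 | 17.5 |
| west | 2.50 | 83.9 | 6.7 |
| west | 4.00 | 81.7 | 6.7 |
| west | 6.00 | 79.4 | 6.0 |
| west | 10.0 | 74.1 | 5.9 |
| west | 12.0 | 71.3 | 6.6 |
| north-west | 2.50 | 56.6 | 20.2 |
| north-west | 5.00 | 57.3 | 11.7 |
| north-west | 8.00 | 51.5 | 10.5 |
| north-west | 10.0 | 47.2 | 10.8 |
| north-west | 12.0 | 43.1 | 10.4 |

(scatter of a reading: 0.3 percentage points)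

- charges are per starting volume, the dose included; the dosed solution carries all of it
- the average divides the monomer in chains by the number of chains begun, living and dead together
- what was read earlier has a scatter of 0.3 percentage points, one standard deviation
- the earlier runs do not show the number of chains; that part of a forecast is a guess

1. whether the average number of monomer units in a chain (chains begun, living or dead) reaches 30 by 10 h (yes / no)
2. average number of monomer units in a chain (chains begun, living or dead) at 10 h

The earlier runs give a ladder of times, fastest first. The feed ends at 0.25 h. Next, in the south-west run, Q sinks towards its plateau with a time of 1.12 h, as read from the readings. Slowest, J in that run loses 7.2 percentage points between 6.00 h and 12.0 h, a drain time of 55.8 h, far longer than the sinking of Q. The flask's loading lies between those of the south-west and west runs, and at 10.0 h those runs read Q at 5.5% and 5.9%, close to their readings at 6.00 h, with J falling in both. So the flask should stand on the slow rung at that time, with Q on a plateau and J declining.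

The reckoning here takes the mean J of the south-west and west runs at that time, 68.0%, for the flask's loading. Dividing by the loading gives 68.0, the turnover count: monomer in chains over D charged, which is the degree of polymerisation if each D begins one chain. That stands above the 30 wanted.

The forecast says yes and 70 units, a little above this reckoning, “Assuming one chain per D (a guess)”.

The flask gives yes and 69.7 units.

    Q + D → Z + J (k = 170 /M/min)
    Q + Z → J + Z, rate k2*[Z]*[Q] (k = 130 /M/min)
    J + Z → Q + Z, rate k3*[Z] as long as [J] is above zero (k = 0.160 /min)
    Q → G (k = 0.00350 /min)

In the flask, J of 69.7% over 1 mol% of D counts 69.7 turnovers, and D already stands at 0% of its charge by 0.250 h. At 1.41 h the path from Q to J uses Q at 6.8 times the rate of the path from Q to G, and the flask reaches the wanted length at 0.414 h, with 34.9% of Q reacted. Counted the same way with one chain per D, the west run's J reading at 10.0 h over 2 mol% gives 37.0 turnovers.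

The data were computed with constants of no real substance; noise was put on by code.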